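# Proposed total synthesis of (13E)-6β-hydroxy-3α,19-bis(3-methylbutanoyloxy)labda-8,13-dien-15-oic acid (29)

Labdane locants are used for every intermediate, including the monocyclic ones: ring A = C1–C5 and C10, ring B = C5–C10, C11 = first side-chain carbon on C9, C17 = methyl on C8, C18 = 4α-methyl, C19 = 4β-CH2O, C20 = methyl on C10. The α face is the one opposite to C20. Compounds of the route are 1–29.

## The problem

Compound 29 is a labdane: a trans-fused decalin whose C9 carries a five-carbon chain ending in an (E)-3-methylbut-2-enoic acid, with a tetrasubstituted C8=C9 double bond. All five stereocentres (C3, C4, C5, C6, C10) sit on ring A or at the ring fusion. C4 and C10 are quaternary and stand 1,3 across C5 with C19 and C20 syn-axial, and both secondary oxygens are axial (3α anti to C19, 6β syn to C19 and C20). C4 can be fixed first by desymmetrising an achiral dione; it then governs its neighbour C3 directly, and C10 only through a weaker 1,3 relay. C4 and C10 together make the equatorial placement of C6 on C5 the stable one, and the finished trans ring fusion leaves only the α face of C6 open to a hydride. The two isovalerate esters will not survive hydrides, carbanions or alkoxides and must come last; the C8=C9 alkene can migrate in strong acid; β-hydroxy ketones on the way can cleave by retro-aldol reaction; and O6 must stay free at the end, which is possible without a protecting group because it is by far the most screened hydroxyl. The feature that opens the route is the sequence O6–C6–C7–C8(=C)–C17, a homoallylic alcohol with a methyl on the alkene carbon: the retron of a carbonyl-ene reaction between an aldehyde carbon C6 on C5 and a C7=C8 isopropenyl unit joined through C9 to C10. An ester on C9 (the future C11) then serves three times: it arrives with the isopropenyl group in a Claisen rearrangement, it draws the new alkene into C8=C9, and it is the handle for the side chain.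

## Retrosynthesis

**Ester C–O bonds at O3 and O19 (29 ⇒ 26 + 27).** The acyl groups are removed first because nothing earlier in the route tolerates them. The precursor is triol acid 26 and 3-methylbutanoic anhydride 27. The forward step must acylate the primary C19 and the axial 3α hydroxyls and leave the 6β hydroxyl, which sits between C19 and C20.

**C15 carboxyl, silyl ethers, then C11–C12 and C13–C16 (26 ⇒ 25 ⇒ 24 ⇒ 23 ⇒ 22 ⇒ 20 + 21).** Saponification and desilylation lead back to methyl ester 24. Its trisubstituted enoate is cut at the C13–C16 methyl (enol phosphate 23, β-keto ester 22) and at C11–C12 (allylic bromide 20 and methyl acetoacetate 21). This is preferred to a Horner–Wadsworth–Emmons reaction on a C13 methyl ketone, which would give E/Z mixtures, and to olefination at C11, which would leave a C11=C12 alkene to reduce selectively. The forward reactions are an SN2 alkylation by the acetoacetate dianion and a cuprate coupling that keeps the alkene geometry.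

**C11 oxidation level and alkene position (20 ⇒ 19 ⇒ 18 ⇒ 17).** Bromide 20 comes from allylic alcohol 19 and this from conjugated ester 18. The C8=C9 alkene of 18 is traced to the exocyclic C8=C17 alkene of β,γ-unsaturated ester 17. Placing the alkene by conjugation with the C9 ester is chosen over acid isomerisation of a C9-alkyl compound, which would give C7/C8 mixtures. The forward step is a base equilibration.

**C6–C7, the key cut (17 ⇒ 16).** Breaking C6–C7 removes ring B and the C6 stereocentre and leaves ring A aldehyde 16 with an isopropenyl arm. Cutting C9–C10 or C5–C10 instead would ask a ring closure to create a quaternary centre; the C6–C7 cut joins two unhindered sp2 carbons and writes the C6 oxygen and the C8 alkene at their final positions. The forward carbonyl-ene closure inherits the trans ring fusion from the diequatorial C5 and C10 substituents of 16 and has only C6 to control.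

**C5–C6 (16 ⇒ 15 ⇒ 14).** The formyl carbon is removed by way of spiro-epoxide 15 to ketone 14. A ketone at C5 is what the ring A chemistry leaves behind and what the C9–C10 bond formation needs. The forward steps are a sulfur-ylide methylenation of a ketone flanked by two quaternary carbons and an epoxide-to-aldehyde rearrangement, after which C5 is set thermodynamically.

**C9–C10 (14 ⇒ 13 ⇒ 10 + 12; 12 ⇒ 11).** A retro-Claisen step cuts C9–C10 and returns allyl enol ether 13, made from methyl enol ether 10 and allylic alcohol 12, which comes from bromide 11. Direct enolate alkylation with 11 would give the linear isomer and cannot join a quaternary to a tertiary carbon; the [3,3] shift gives the branched arm with the ester on C9 and the isopropenyl group intact. The forward step must deliver the arm to the α face of C10.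

**C10–C20, C3 configuration, C4–C19 (10 ⇒ 9 ⇒ 8 ⇒ 7 ⇒ 6 ⇒ 5 ⇒ 4 ⇒ 3 ⇒ 1 + 2).** Enol ether 10 comes from ketone 9, and 9 from 8 by methylation at C10, the only enolisable position. The 3α oxygen of 8 is traced through 7 and ester 6 to the cis ketol 5 by inversion, because enzymatic reduction of dione 4 gives the hydroxyl cis to C19. Dione 4 is the silyl ether of 3, the aldol adduct of 2-methylcyclohexane-1,3-dione 1 and formaldehyde 2. The enzymatic step sets C4, the anchor for all other centres.

## Roads not taken

**Alternative 1:** intramolecular Diels–Alder reaction across C5–C10 and C8–C9. Heating triene A2 (silyl dienol ether C5=C6–C7=C8, trisubstituted enoate C9=C10, four-carbon tether C1–C4) would close both rings to A1. Its merits are real: two rings and four stereocentres in one step, a convergent open-chain precursor, and a C6 silyl enol ether that becomes the 6-ketone and hence the 6β-alcohol by hydride attack from the α face. In ring-forming economy it is better than the chosen plan. Its weak points are the dienophile, whose β carbon must become quaternary C10 and is therefore slow to react; the trans ring fusion, which depends on one of two folding modes; and the quaternary C4, which must already exist in the open chain and bias that folding. A1 also carries C8 as an sp3 methine, so C8=C9 needs a later dehydrogenation, and C3 and C19 need reduction. The chosen plan is longer but sets each centre in a separate step and delivers the C6 oxygen and the C8 alkene directly.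

**Alternative 2:** Ireland–Claisen ring contraction across C9–C10. The silyl ketene acetal of δ-lactone A4 would rearrange through a boat to acid A3, forming C9–C10, breaking C6–O and closing ring B with a C5=C6 alkene. Its strong point is C10: chirality is transferred suprafacially from the C6 carbinol, a more reliable relay than the facial bias used in step 10 of the chosen plan, and this must be conceded. Against it, A4 needs a metalated tetrasubstituted ring A alkene and a chiral aldehyde, and the shift must build a quaternary centre at that hindered terminus. A3 has no C6 oxygen: hydroboration of C5=C6 would give the 6α-alcohol and a further oxidation and reduction. C8 is again sp3. The chosen plan has the weaker C10 control but fewer adjustments after ring closure.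

**Alternative 3:** intermolecular Diels–Alder reaction across C1–C10 and C4–C5. Diene A7 would add to the symmetrical quinone monoketal A6 to give the cis-fused adduct A5, with ring B coming from an aromatic precursor. It is the shortest way to a functionalised decalin, and in step count to the bicycle it beats the chosen plan. Its weak points are that it is racemic unless a chiral Lewis acid for this dienophile class is found, that the ring fusion is cis and must be epimerised at C5 through the C6 ketone, that C4 is tertiary and needs a stereoselective methylation, and that ring B has the wrong pattern: the C9 ketone and C7=C8 enone must be turned into C8=C9 with a C11 chain. The chosen plan takes its absolute configuration from an enzymatic desymmetrisation and builds ring B with the final oxidation pattern.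

Key step: step 13

Assumption: the ketoreductase of step 3 shows the selectivity known for baker's-yeast reduction of 2-allyl- and 2-propargyl-2-methylcyclohexane-1,3-diones (3S carbinol, hydroxyl cis to the larger substituent on the quaternary carbon).

## Route

Step 1
Reactants: 1 2-methylcyclohexane-1,3-dione; 2 formaldehyde (37% aqueous)
Product: 3 2-(hydroxymethyl)-2-methylcyclohexane-1,3-dione
Conditions: aq. HCHO, NaHCO3 (cat.), H2O, rt
Reagents that add atoms: none
Why: Aldol hydroxymethylation of the enolised 1,3-dione at its only nucleophilic carbon (the future C4) forms C4–C19; the product is achiral, and mild bicarbonate with prompt silylation limits retro-aldol loss of formaldehyde.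

Step 2
Reactants: 3 2-(hydroxymethyl)-2-methylcyclohexane-1,3-dione
Product: 4 2-({[tert-butyl(dimethyl)silyl]oxy}methyl)-2-methylcyclohexane-1,3-dione
Conditions: TBSCl, imidazole, CH2Cl2, 0 °C → rt
Reagents that add atoms: tert-butyldimethylsilyl chloride, CC(C)(C)[Si](C)(C)Cl
Why: Silylation of the primary alcohol blocks the retro-aldol path and makes CH2OTBS clearly the larger of the two substituents on the quaternary carbon for the enzymatic step.

Step 3
Reactants: 4 2-({[tert-butyl(dimethyl)silyl]oxy}methyl)-2-methylcyclohexane-1,3-dione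
Product: 5 (2S,3S)-2-({[tert-butyl(dimethyl)silyl]oxy}methyl)-3-hydroxy-2-methylcyclohexan-1-one (hydroxyl cis to CH2OTBS)
Conditions: (S)-selective ketoreductase of the baker's-yeast type, NADP+ (cat.), i-PrOH, phosphate buffer pH 7, DMSO (5%), 30 °C
Reagents that add atoms: none
Why: Enzymatic desymmetrising mono-reduction of a 2,2-disubstituted cyclohexane-1,3-dione: the enzyme picks one enantiotopic carbonyl and delivers hydride anti to the larger CH2OTBS group, which fixes C4 (4α-methyl, 4β-CH2O) and gives the 3S (3β) carbinol. Only C4 is kept; C3 is inverted in step 4.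

Step 4
Reactants: 5 (2S,3S)-2-({[tert-butyl(dimethyl)silyl]oxy}methyl)-3-hydroxy-2-methylcyclohexan-1-one
Product: 6 (1R,2S)-2-({[tert-butyl(dimethyl)silyl]oxy}methyl)-2-methyl-3-oxocyclohexyl 4-nitrobenzoate (ester oxygen trans to CH2OTBS)
Conditions: 4-O2NC6H4CO2H, PPh3, DIAD, toluene, 0 °C → rt
Reagents that add atoms: 4-nitrobenzoic acid, O=C(O)c1ccc(cc1)[N+](=O)[O-]
Why: Mitsunobu inversion with an acidic carboxylic acid, as used for the 2,2-dimethyl analogue of this ketol; the carboxylate attacks C3 from the α face with inversion, giving the 3α oxygen anti to C19. The neighbouring sp2 carbonyl carbon removes one syn-axial hydrogen from the path of the nucleophile.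

Step 5
Reactants: 6 (1R,2S)-2-({[tert-butyl(dimethyl)silyl]oxy}methyl)-2-methyl-3-oxocyclohexyl 4-nitrobenzoate
Product: 7 (2S,3R)-2-({[tert-butyl(dimethyl)silyl]oxy}methyl)-3-hydroxy-2-methylcyclohexan-1-one (hydroxyl trans to CH2OTBS)
Conditions: K2CO3 (0.2 equiv), MeOH, 0 °C
Reagents that add atoms: none
Why: Transesterification of the activated 4-nitrobenzoate with catalytic carbonate at low temperature frees the 3α-alcohol before the β-hydroxy ketone can cleave by retro-aldol reaction.

Step 6
Reactants: 7 (2S,3R)-2-({[tert-butyl(dimethyl)silyl]oxy}methyl)-3-hydroxy-2-methylcyclohexan-1-one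
Product: 8 (2S,3R)-3-{[tert-butyl(dimethyl)silyl]oxy}-2-({[tert-butyl(dimethyl)silyl]oxy}methyl)-2-methylcyclohexan-1-one
Conditions: TBSOTf, 2,6-lutidine, CH2Cl2, −78 → 0 °C
Reagents that add atoms: tert-butyldimethylsilyl trifluoromethanesulfonate, CC(C)(C)[Si](C)(C)OS(=O)(=O)C(F)(F)F
Why: Silyl triflate with a hindered base silylates the neopentyl-type secondary alcohol without base-induced retro-aldol cleavage.

Step 7
Reactants: 8 (2S,3R)-3-{[tert-butyl(dimethyl)silyl]oxy}-2-({[tert-butyl(dimethyl)silyl]oxy}methyl)-2-methylcyclohexan-1-one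
Product: 9 (2S,3R,6RS)-3-{[tert-butyl(dimethyl)silyl]oxy}-2-({[tert-butyl(dimethyl)silyl]oxy}methyl)-2,6-dimethylcyclohexan-1-one (C10 epimers)
Conditions: LiN(i-Pr)2, THF, −78 °C; MeI, −78 → −20 °C
Reagents that add atoms: iodomethane, CI
Why: Kinetic enolate methylation: C4 is quaternary, so deprotonation can occur only at C10, and the methyl becomes C20. Both C10 epimers are used because C10 becomes trigonal in step 8.

Step 8
Reactants: 9 (2S,3R,6RS)-3-{[tert-butyl(dimethyl)silyl]oxy}-2-({[tert-butyl(dimethyl)silyl]oxy}methyl)-2,6-dimethylcyclohexan-1-one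
Product: 10 ring A methyl enol ether: 5-methoxy-3α-(TBSO)-4β-(TBSOCH2)-4α,10-dimethylcyclohex-5(10)-ene
Conditions: HC(OMe)3, PPTS (cat.), 50 °C, volatiles distilled off
Reagents that add atoms: trimethyl orthoformate, COC(OC)OC
Why: Acid-catalysed enol ether formation with orthoformate: 2,2,6-trisubstituted cyclohexanones give the enol ether in place of the strained dimethyl ketal, and only C10 carries a hydrogen, so a single regioisomer forms. The weak acid and the absence of methanol as solvent spare the silyl ethers.

Step 9
Reactants: 11 methyl (E)-4-bromo-3-methylbut-2-enoate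
Product: 12 methyl (E)-4-hydroxy-3-methylbut-2-enoate
Conditions: CaCO3, H2O–dioxane (1:1), 90 °C
Reagents that add atoms: water, O
Why: Hydrolysis of the activated primary allylic bromide by water, buffered by carbonate; the neutral medium keeps the E geometry and so prevents lactonisation to the butenolide.

Step 10
Reactants: 10 ring A methyl enol ether; 12 methyl (E)-4-hydroxy-3-methylbut-2-enoate
Product: 14 ring A ketone: methyl 2-[3α-(TBSO)-4β-(TBSOCH2)-4α,10β-dimethyl-5-oxocyclohexan-10-yl]-3-methylbut-3-enoate (arm α on C10; C9 with CO2Me β-equatorial after ring closure), via allyl enol ether 13 (not isolated)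
Conditions: 12 (3 equiv), EtCO2H (10 mol%), xylene, 140 °C, MeOH distilled off
Reagents that add atoms: none
Why: Acid-catalysed enol-ether exchange gives 13, which undergoes Claisen [3,3] rearrangement in the same flask (ketal-Claisen variant) and forms C9–C10 with the isopropenyl group unmasked. The larger CH2OTBS group on C4 should sit pseudo-axial on the β face (A(1,2) strain with the enol-ether oxygen, anti to 3α-OTBS), so the allyl unit migrates on the α face and C20 ends up β. The chair transition state with the E alkene places CO2Me equatorial and sets C9 as drawn; that centre is erased in step 14.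

Step 11
Reactants: 14 ring A ketone
Product: 15 spiro-epoxide of 14 (1-oxaspiro[2.5]octane; spiro carbon C5, either configuration)
Conditions: Me3S+ I−, KN(SiMe3)2, THF, −10 °C → rt
Reagents that add atoms: trimethylsulfonium iodide, C[S+](C)C.[I-]
Why: Corey–Chaykovsky methylenation: the small, non-stabilised sulfonium ylide adds to a ketone flanked by two quaternary carbons (no enolisation possible) and the betaine closes to the epoxide, bringing in C6. The configuration at the spiro carbon does not matter because step 12 passes through a trigonal C5.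

Step 12
Reactants: 15 spiro-epoxide
Product: 16 ring A aldehyde: methyl 2-[3α-(TBSO)-4β-(TBSOCH2)-5β-formyl-4α,10β-dimethylcyclohexan-10-yl]-3-methylbut-3-enoate (5α-H)
Conditions: BF3·OEt2 (0.2 equiv), CH2Cl2, −78 → −40 °C; then K2CO3 (cat.), MeOH, 0 °C
Reagents that add atoms: none
Why: Meinwald rearrangement: the Lewis acid opens the 2,2-disubstituted oxirane to the tertiary C5 cation and hydride shifts from C6 to C5, giving the aldehyde. Brief carbonate treatment equilibrates C5 through the enol to the epimer with equatorial formyl (trans to the C9 arm), the arrangement free of a syn-axial contact with 3α-OTBS; the far less acidic C9 hydrogen of the ester is not touched.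

Step 13
Reactants: 16 ring A aldehyde
Product: 17 methyl 3α,19-bis(TBSO)-6β-hydroxy-12,13,14,15,16-pentanorlabd-8(17)-en-11-oate (9α-H)
Conditions: Me2AlCl (2.0 equiv), CH2Cl2, −78 → −20 °C
Reagents that add atoms: none
Why: Me2AlCl binds the aldehyde oxygen, and C6 is attacked by the terminus C7 of the 1,1-disubstituted alkene while a hydrogen of the C17 methyl moves to oxygen: a type 2 intramolecular carbonyl-ene (Prins-type) reaction, the known route from δ,ε-unsaturated aldehydes to 3-methylenecyclohexanols. Ring B closes as a six-membered chair in which the enophile is tethered to the central ene carbon C8 through C9–C10–C5; the C5–C6 and C10–C9 bonds are equatorial on ring A, so the trans ring fusion is inherited from 16 and is not at stake. The only new stereocentre is C6: in the concerted path the oxygen must be axial to reach the transferring hydrogen, which gives the 6β-alcohol. The ester on C9 destabilises a free C8 cation and should therefore favour this concerted path over a stepwise closure with equatorial oxygen. The selectivity needed is that the axial oxygen passes between C19 and C20; the aluminium sits anti to C5 and points away from both. The adduct loses methane to give an aluminium alkoxide, which protects the exocyclic alkene from proton-induced isomerisation. The second equivalent of Me2AlCl is held by the ester.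

Step 14
Reactants: 17 methyl 3α,19-bis(TBSO)-6β-hydroxy-12,13,14,15,16-pentanorlabd-8(17)-en-11-oate
Product: 18 methyl 3α,19-bis(TBSO)-6β-hydroxy-12,13,14,15,16-pentanorlabd-8-en-11-oate
Conditions: NaOMe, MeOH, 65 °C
Reagents that add atoms: none
Why: Base equilibration of the β,γ-unsaturated ester through its dienolate into the conjugated tetrasubstituted C8=C9 enoate, the isomerisation known for bicyclofarnesoate-type esters; the C9 stereocentre disappears, and a C7=C8 isomer or a C8 chloride from a stepwise closure in step 13 would drain into the same product.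

Step 15
Reactants: 18 methyl 3α,19-bis(TBSO)-6β-hydroxy-12,13,14,15,16-pentanorlabd-8-en-11-oate
Product: 19 3α,19-bis(TBSO)-12,13,14,15,16-pentanorlabd-8-ene-6β,11-diol
Conditions: i-Bu2AlH (4 equiv), CH2Cl2, −78 → 0 °C; aq. KNaC4H4O6
Reagents that add atoms: none
Why: Hydride reduction of the hindered conjugated ester to the allylic alcohol, 1,2 only; the excess reagent takes up the free 6β-hydroxyl as its aluminate.

Step 16
Reactants: 19 3α,19-bis(TBSO)-12,13,14,15,16-pentanorlabd-8-ene-6β,11-diol
Product: 20 11-bromo-3α,19-bis(TBSO)-12,13,14,15,16-pentanorlabd-8-en-6β-ol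
Conditions: CBr4, PPh3, 2,6-lutidine, CH2Cl2, −20 °C
Reagents that add atoms: carbon tetrabromide, BrC(Br)(Br)Br
Why: Appel bromination: the primary allylic alcohol reacts much faster than the axial 6β-hydroxyl screened by C19 and C20, and the buffered neutral medium keeps the alkene in place. The bromide is used at once.

Step 17
Reactants: 20 11-bromo-3α,19-bis(TBSO)-12,13,14,15,16-pentanorlabd-8-en-6β-ol; 21 methyl 3-oxobutanoate
Product: 22 methyl 3α,19-bis(TBSO)-6β-hydroxy-13-oxo-16-norlabd-8-en-15-oate
Conditions: 21 (4 equiv), NaH, THF, 0 °C; n-BuLi, 0 °C; then 20, 0 °C → rt; aq. NH4Cl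
Reagents that add atoms: none
Why: γ-Alkylation of the acetoacetate dianion: its terminal carbanion displaces the primary allylic bromide (SN2) and forms C11–C12. One equivalent of dianion is spent on the free hydroxyl, and the resulting alkoxide cannot reach C11 because the ring would have to contain a trans double bond.

Step 18
Reactants: 22 methyl 3α,19-bis(TBSO)-6β-hydroxy-13-oxo-16-norlabd-8-en-15-oate
Product: 23 methyl (13Z)-3α,19-bis(TBSO)-13-(diethoxyphosphoryloxy)-6β-hydroxy-16-norlabda-8,13-dien-15-oate
Conditions: NaH (1.05 equiv), Et2O, 0 °C; ClP(O)(OEt)2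
Reagents that add atoms: diethyl chlorophosphate, CCOP(=O)(Cl)OCC
Why: The chelated sodium enolate of the β-keto ester is phosphorylated on oxygen and gives the Z enol phosphate; one equivalent of NaH deprotonates only the β-keto ester, which is far more acidic than the hindered alcohol.

Step 19
Reactants: 23 methyl (13Z)-3α,19-bis(TBSO)-13-(diethoxyphosphoryloxy)-6β-hydroxy-16-norlabda-8,13-dien-15-oate
Product: 24 methyl (13E)-3α,19-bis(TBSO)-6β-hydroxylabda-8,13-dien-15-oate
Conditions: Me2CuLi (5 equiv, from MeLi and CuI), Et2O, −78 → −45 °C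
Reagents that add atoms: lithium dimethylcuprate, [Li+].C[Cu-]C
Why: Cuprate substitution of a β-(phosphoryloxy) enoate with retention of alkene geometry, the established stereospecific route to 3-methyl-2-enoates: the new methyl C16 ends up cis to the ester, which is the 13E isomer. The excess reagent covers the free hydroxyl.

Step 20
Reactants: 24 methyl (13E)-3α,19-bis(TBSO)-6β-hydroxylabda-8,13-dien-15-oate
Product: 25 (13E)-3α,19-bis(TBSO)-6β-hydroxylabda-8,13-dien-15-oic acid
Conditions: LiOH·H2O, THF–MeOH–H2O, 50 °C; then 1 M HCl to pH 3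
Reagents that add atoms: lithium hydroxide, [Li+].[OH-]
Why: Saponification of the methyl enoate while no other ester is present; the conjugated E alkene and the hindered silyl ethers should stand aqueous hydroxide.

Step 21
Reactants: 25 (13E)-3α,19-bis(TBSO)-6β-hydroxylabda-8,13-dien-15-oic acid
Product: 26 (13E)-3α,6β,19-trihydroxylabda-8,13-dien-15-oic acid
Conditions: HF·pyridine, pyridine, THF, 0 → 40 °C
Reagents that add atoms: none
Why: Fluoride cleaves both silyl ethers through Si–F bond formation; the pyridine-buffered reagent avoids the strong acid that could move the tetrasubstituted alkene.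

Step 22
Reactants: 26 (13E)-3α,6β,19-trihydroxylabda-8,13-dien-15-oic acid; 27 3-methylbutanoic anhydride
Product: 29 (13E)-6β-hydroxy-3α,19-bis(3-methylbutanoyloxy)labda-8,13-dien-15-oic acid, via C15 mixed anhydride 28 (not isolated)
Conditions: 27 (5 equiv), DMAP (0.2 equiv), pyridine, CH2Cl2, 0 °C → rt; then H2O–pyridine, rt
Reagents that add atoms: water, O
Why: DMAP-catalysed acylation of the primary C19 and the axial 3α hydroxyls; the 6β-hydroxyl, axial and syn to both C19 and C20, should remain free as it does in the target. The C15 acid is tied up for the time being as mixed anhydride 28, from which DMAP transfers the more electrophilic isovaleryl group, and 28 is hydrolysed in the aqueous pyridine work-up.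

## Compound list

1 | 2-methylcyclohexane-1,3-dione | CC1C(=O)CCCC1=O | starting material
2 | formaldehyde | C=O | starting material
3 | 2-(hydroxymethyl)-2-methylcyclohexane-1,3-dione | CC1(CO)C(=O)CCCC1=O | intermediate
4 | 2-({[tert-butyl(dimethyl)silyl]oxy}methyl)-2-methylcyclohexane-1,3-dione | CC1(CO[Si](C)(C)C(C)(C)C)C(=O)CCCC1=O | intermediate
5 | (2S,3S)-2-({[tert-butyl(dimethyl)silyl]oxy}methyl)-3-hydroxy-2-methylcyclohexan-1-one | O=C1CCC[C@H](O)[C@]1(C)CO[Si](C)(C)C(C)(C)C | intermediate
6 | (1R,2S)-2-({[tert-butyl(dimethyl)silyl]oxy}methyl)-2-methyl-3-oxocyclohexyl 4-nitrobenzoate | O=C1CCC[C@@H](OC(=O)c2ccc(cc2)[N+](=O)[O-])[C@]1(C)CO[Si](C)(C)C(C)(C)C | intermediate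
7 | (2S,3R)-2-({[tert-butyl(dimethyl)silyl]oxy}methyl)-3-hydroxy-2-methylcyclohexan-1-one | O=C1CCC[C@@H](O)[C@]1(C)CO[Si](C)(C)C(C)(C)C | intermediate
8 | (2S,3R)-3-{[tert-butyl(dimethyl)silyl]oxy}-2-({[tert-butyl(dimethyl)silyl]oxy}methyl)-2-methylcyclohexan-1-one | O=C1CCC[C@@H](O[Si](C)(C)C(C)(C)C)[C@]1(C)CO[Si](C)(C)C(C)(C)C | intermediate
9 | (2S,3R,6RS)-3-{[tert-butyl(dimethyl)silyl]oxy}-2-({[tert-butyl(dimethyl)silyl]oxy}methyl)-2,6-dimethylcyclohexan-1-one (C10 epimers, centre left open) | O=C1C(C)CC[C@@H](O[Si](C)(C)C(C)(C)C)[C@]1(C)CO[Si](C)(C)C(C)(C)C | intermediate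
10 | ring A methyl enol ether, 5-methoxy-3α-(TBSO)-4β-(TBSOCH2)-4α,10-dimethylcyclohex-5(10)-ene | COC1=C(C)CC[C@@H](O[Si](C)(C)C(C)(C)C)[C@]1(C)CO[Si](C)(C)C(C)(C)C | intermediate
11 | methyl (E)-4-bromo-3-methylbut-2-enoate | COC(=O)/C=C(\C)CBr | starting material
12 | methyl (E)-4-hydroxy-3-methylbut-2-enoate | COC(=O)/C=C(\C)CO | intermediate
13 | allyl enol ether, methyl (E)-3-methyl-4-(ring A C5 enol oxygen)but-2-enoate | COC(=O)/C=C(\C)COC1=C(C)CC[C@@H](O[Si](C)(C)C(C)(C)C)[C@]1(C)CO[Si](C)(C)C(C)(C)C | intermediate (not isolated)
14 | ring A ketone, methyl 2-[3α-(TBSO)-4β-(TBSOCH2)-4α,10β-dimethyl-5-oxocyclohexan-10-yl]-3-methylbut-3-enoate | C=C(C)[C@H](C(=O)OC)[C@@]1(C)CC[C@@H](O[Si](C)(C)C(C)(C)C)[C@](C)(CO[Si](C)(C)C(C)(C)C)C1=O | intermediate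
15 | spiro-epoxide of 14 (spiro carbon C5 left open) | C=C(C)[C@H](C(=O)OC)[C@@]1(C)CC[C@@H](O[Si](C)(C)C(C)(C)C)[C@](C)(CO[Si](C)(C)C(C)(C)C)C12CO2 | intermediate
16 | ring A aldehyde, 5β-formyl (5α-H) with C10 β-methyl and α arm | C=C(C)[C@H](C(=O)OC)[C@@]1(C)CC[C@@H](O[Si](C)(C)C(C)(C)C)[C@](C)(CO[Si](C)(C)C(C)(C)C)[C@@H]1C=O | intermediate
17 | methyl 3α,19-bis(TBSO)-6β-hydroxy-12,13,14,15,16-pentanorlabd-8(17)-en-11-oate | C=C1[C@H](C(=O)OC)[C@@]2(C)CC[C@@H](O[Si](C)(C)C(C)(C)C)[C@](C)(CO[Si](C)(C)C(C)(C)C)[C@@H]2[C@H](O)C1 | intermediate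
18 | methyl 3α,19-bis(TBSO)-6β-hydroxy-12,13,14,15,16-pentanorlabd-8-en-11-oate | CC1=C(C(=O)OC)[C@@]2(C)CC[C@@H](O[Si](C)(C)C(C)(C)C)[C@](C)(CO[Si](C)(C)C(C)(C)C)[C@@H]2[C@H](O)C1 | intermediate
19 | 3α,19-bis(TBSO)-12,13,14,15,16-pentanorlabd-8-ene-6β,11-diol | CC1=C(CO)[C@@]2(C)CC[C@@H](O[Si](C)(C)C(C)(C)C)[C@](C)(CO[Si](C)(C)C(C)(C)C)[C@@H]2[C@H](O)C1 | intermediate
20 | 11-bromo-3α,19-bis(TBSO)-12,13,14,15,16-pentanorlabd-8-en-6β-ol | CC1=C(CBr)[C@@]2(C)CC[C@@H](O[Si](C)(C)C(C)(C)C)[C@](C)(CO[Si](C)(C)C(C)(C)C)[C@@H]2[C@H](O)C1 | intermediate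
21 | methyl 3-oxobutanoate | COC(=O)CC(C)=O | starting material
22 | methyl 3α,19-bis(TBSO)-6β-hydroxy-13-oxo-16-norlabd-8-en-15-oate | CC1=C(CCC(=O)CC(=O)OC)[C@@]2(C)CC[C@@H](O[Si](C)(C)C(C)(C)C)[C@](C)(CO[Si](C)(C)C(C)(C)C)[C@@H]2[C@H](O)C1 | intermediate
23 | methyl (13Z)-3α,19-bis(TBSO)-13-(diethoxyphosphoryloxy)-6β-hydroxy-16-norlabda-8,13-dien-15-oate | CC1=C(CC/C(OP(=O)(OCC)OCC)=C/C(=O)OC)[C@@]2(C)CC[C@@H](O[Si](C)(C)C(C)(C)C)[C@](C)(CO[Si](C)(C)C(C)(C)C)[C@@H]2[C@H](O)C1 | intermediate
24 | methyl (13E)-3α,19-bis(TBSO)-6β-hydroxylabda-8,13-dien-15-oate | CC1=C(CC/C(C)=C/C(=O)OC)[C@@]2(C)CC[C@@H](O[Si](C)(C)C(C)(C)C)[C@](C)(CO[Si](C)(C)C(C)(C)C)[C@@H]2[C@H](O)C1 | intermediate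
25 | (13E)-3α,19-bis(TBSO)-6β-hydroxylabda-8,13-dien-15-oic acid | CC1=C(CC/C(C)=C/C(=O)O)[C@@]2(C)CC[C@@H](O[Si](C)(C)C(C)(C)C)[C@](C)(CO[Si](C)(C)C(C)(C)C)[C@@H]2[C@H](O)C1 | intermediate
26 | (13E)-3α,6β,19-trihydroxylabda-8,13-dien-15-oic acid | CC1=C(CC/C(C)=C/C(=O)O)[C@@]2(C)CC[C@@H](O)[C@](C)(CO)[C@@H]2[C@H](O)C1 | intermediate
27 | 3-methylbutanoic anhydride | CC(C)CC(=O)OC(=O)CC(C)C | starting material
28 | C15 mixed anhydride of 29 with 3-methylbutanoic acid | CC1=C(CC/C(C)=C/C(=O)OC(=O)CC(C)C)[C@@]2(C)CC[C@@H](OC(=O)CC(C)C)[C@](C)(COC(=O)CC(C)C)[C@@H]2[C@H](O)C1 | intermediate (not isolated)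
29 | (13E)-6β-hydroxy-3α,19-bis(3-methylbutanoyloxy)labda-8,13-dien-15-oic acid (3R,4S,5R,6R,10S) | CC1=C(CC/C(C)=C/C(=O)O)[C@@]2(C)CC[C@@H](OC(=O)CC(C)C)[C@](C)(COC(=O)CC(C)C)[C@@H]2[C@H](O)C1 | target

## Step count and risks

Total: 22 steps. Longest linear sequence: 21 steps (from 1 through steps 1–8 and 10–22); step 9 is a one-step side branch.

**Step 13 (key step).** The aluminium-bound oxygen may take the equatorial position to escape C19 and C20. The closure would then run stepwise through the C8 cation and give the 6α-alcohol, with loss of regiocontrol in the proton loss or with chloride capture at C8. Fallback, from 16 back to 17: the cyclisation is run as before, and the 6α-alcohol F1 (or the epimer mixture) is oxidised with Dess–Martin periodinane (NaHCO3 buffer) to the 6-ketone F2. NaBH4 with CeCl3·7H2O in MeOH at −40 °C then delivers hydride from the α face, the β face being closed by C19 and C20, and gives 17. Alkene isomers and a C8 chloride need no separate treatment because step 14 leads them to 18.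

**Step 4.** SN2 displacement at a carbinol next to a quaternary carbon is slow; the activated alcohol may eliminate towards C2 or return with retention. Fallback, from 5 to 8: inversion by oxidation and hydroxyl-directed reduction. The C5 ketone of 5 is masked as ethylene ketal F3 ((Me3SiOCH2)2, Me3SiOTf cat.), the C3 hydroxyl is oxidised to ketone F4 (Dess–Martin periodinane), and the C19 silyl ether is removed (HF·pyridine) to give hydroxy ketone F5. Me4NBH(OAc)3 in MeCN–AcOH then delivers hydride from the C19 oxygen and places the new hydroxyl anti to C19 (diol F6). Silylation of both hydroxyls (TBSOTf, 2,6-lutidine) gives F7, and ketal hydrolysis (PPTS, wet acetone) returns 8.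

**Step 10.** Enol-ether exchange at the hindered C5 may be slow, so that alcohol 12 isomerises and lactonises first; and the facial preference of the [3,3] shift at C10 rests on a conformational bias of modest size, so the C10 epimer may form in quantity. Fallback, from 9 to 14 without 10: the allyl enol ether is made under basic conditions. Alcohol 12 is converted into mesylate F8 (MsCl, Et3N), and the potassium enolate of 9 (KN(SiMe3)2, THF–DMPU, −78 °C), whose carbon terminus is shielded on both sides, is alkylated on oxygen to give 13. Without acid present, 13 can be rearranged in toluene at the lowest workable temperature to 14, which should sharpen the facial preference; C10 epimers are separated at 14.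

**Step 11.** The ylide may act as a base at C9 instead of adding to the shielded carbonyl, which would move the arm's alkene into conjugation and destroy the ene component. Fallback, from 14 to 15: chloromethyllithium, generated in the presence of 14 from ICH2Cl and MeLi·LiBr at −78 °C, adds faster than it deprotonates; the lithium alkoxide of chlorohydrin F9 closes to 15 on warming.

**Step 14.** The conjugated ester is twisted by its neighbours on C8 and C10, so the equilibrium may stop short of full conversion. Fallback, from 17 to 19: the alkene is moved at the aldehyde level, where conjugation is decisive. i-Bu2AlH reduces 17 to diol F10; TEMPO/PhI(OAc)2 oxidises only the primary alcohol to the β,γ-unsaturated aldehyde F11; a trace of DBU gives the conjugated enal F12; NaBH4 returns 19.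

**Step 22.** The axial 3α-hydroxyl may acylate sluggishly, and forcing conditions may then begin to acylate O6 or cause acyl migration from O19 to O6. Fallback, from 25 to 29: C6 is carried as a ketone through the acylation. Dess–Martin oxidation of 25, whose only free hydroxyl is O6, gives keto acid F13; HF·pyridine gives diol F14, which may sit in equilibrium with its 6,19-hemiketal. Acylation with 27 and DMAP, now without a competing secondary hydroxyl on ring B, gives F15, and NaBH4/CeCl3·7H2O at −40 °C reduces the ketone from the α face to 29 without touching the esters.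

## Further compounds

F1 | step 13 | methyl 3α,19-bis(TBSO)-6α-hydroxy-12,13,14,15,16-pentanorlabd-8(17)-en-11-oate | C=C1[C@H](C(=O)OC)[C@@]2(C)CC[C@@H](O[Si](C)(C)C(C)(C)C)[C@](C)(CO[Si](C)(C)C(C)(C)C)[C@@H]2[C@@H](O)C1
F2 | step 13 | methyl 3α,19-bis(TBSO)-6-oxo-12,13,14,15,16-pentanorlabd-8(17)-en-11-oate | C=C1[C@H](C(=O)OC)[C@@]2(C)CC[C@@H](O[Si](C)(C)C(C)(C)C)[C@](C)(CO[Si](C)(C)C(C)(C)C)[C@@H]2C(=O)C1
F3 | step 4 | ethylene ketal of 5 (C5 dioxolane, 3β-OH, C19-OTBS) | C12(OCCO2)CCC[C@H](O)[C@]1(C)CO[Si](C)(C)C(C)(C)C
F4 | step 4 | 3-oxo ethylene ketal (C19-OTBS) | C12(OCCO2)CCCC(=O)[C@]1(C)CO[Si](C)(C)C(C)(C)C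
F5 | step 4 | 3-oxo ethylene ketal with free C19 hydroxyl | C12(OCCO2)CCCC(=O)[C@]1(C)CO
F6 | step 4 | 3α,19-diol ethylene ketal | C12(OCCO2)CCC[C@@H](O)[C@]1(C)CO
F7 | step 4 | ethylene ketal of 8 | C12(OCCO2)CCC[C@@H](O[Si](C)(C)C(C)(C)C)[C@]1(C)CO[Si](C)(C)C(C)(C)C
F8 | step 10 | methyl (E)-4-(methanesulfonyloxy)-3-methylbut-2-enoate | COC(=O)/C=C(\C)COS(C)(=O)=O
F9 | step 11 | C5 chlorohydrin of 14 (5-hydroxy-5-chloromethyl) | C=C(C)[C@H](C(=O)OC)[C@@]1(C)CC[C@@H](O[Si](C)(C)C(C)(C)C)[C@](C)(CO[Si](C)(C)C(C)(C)C)C1(O)CCl
F10 | step 14 | 3α,19-bis(TBSO)-12,13,14,15,16-pentanorlabd-8(17)-ene-6β,11-diol | C=C1[C@H](CO)[C@@]2(C)CC[C@@H](O[Si](C)(C)C(C)(C)C)[C@](C)(CO[Si](C)(C)C(C)(C)C)[C@@H]2[C@H](O)C1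
F11 | step 14 | 3α,19-bis(TBSO)-6β-hydroxy-12,13,14,15,16-pentanorlabd-8(17)-en-11-al | C=C1[C@H](C=O)[C@@]2(C)CC[C@@H](O[Si](C)(C)C(C)(C)C)[C@](C)(CO[Si](C)(C)C(C)(C)C)[C@@H]2[C@H](O)C1
F12 | step 14 | 3α,19-bis(TBSO)-6β-hydroxy-12,13,14,15,16-pentanorlabd-8-en-11-al | CC1=C(C=O)[C@@]2(C)CC[C@@H](O[Si](C)(C)C(C)(C)C)[C@](C)(CO[Si](C)(C)C(C)(C)C)[C@@H]2[C@H](O)C1
F13 | step 22 | (13E)-3α,19-bis(TBSO)-6-oxolabda-8,13-dien-15-oic acid | CC1=C(CC/C(C)=C/C(=O)O)[C@@]2(C)CC[C@@H](O[Si](C)(C)C(C)(C)C)[C@](C)(CO[Si](C)(C)C(C)(C)C)[C@@H]2C(=O)C1
F14 | step 22 | (13E)-3α,19-dihydroxy-6-oxolabda-8,13-dien-15-oic acid | CC1=C(CC/C(C)=C/C(=O)O)[C@@]2(C)CC[C@@H](O)[C@](C)(CO)[C@@H]2C(=O)C1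
F15 | step 22 | (13E)-3α,19-bis(3-methylbutanoyloxy)-6-oxolabda-8,13-dien-15-oic acid | CC1=C(CC/C(C)=C/C(=O)O)[C@@]2(C)CC[C@@H](OC(=O)CC(C)C)[C@](C)(COC(=O)CC(C)C)[C@@H]2C(=O)C1
A1 | alternative 1 | trans-fused decalin silyl enol ether (C6-OTBS, C3 dioxolane, C4 and C9 methyl esters) | C[C@@H]1[C@H](C(=O)OC)[C@@]2(C)CCC3(OCCO3)[C@](C)(C(=O)OC)[C@@H]2C(O[Si](C)(C)C(C)(C)C)=C1
A2 | alternative 1 | open-chain triene (silyl dienol ether and trisubstituted enoate joined by the C1–C4 tether) | C/C=C/C(O[Si](C)(C)C(C)(C)C)=C/[C@@](C)(C(=O)OC)C1(OCCO1)CC/C(C)=C/C(=O)OC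
A3 | alternative 2 | Δ5-octalin C9 carboxylic acid with quaternary C10 | C[C@H]1[C@@H](C(=O)O)[C@@]2(C)CC[C@@H](O[Si](C)(C)C(C)(C)C)[C@](C)(CO[Si](C)(C)C(C)(C)C)C2=CC1
A4 | alternative 2 | δ-lactone, 4-methyl-6-(ring A cyclohex-5(10)-en-5-yl)oxan-2-one | O=C1C[C@H](C)C[C@H](O1)C2=C(C)CC[C@@H](O[Si](C)(C)C(C)(C)C)[C@]2(C)CO[Si](C)(C)C(C)(C)C
A5 | alternative 3 | cis-fused adduct with C9 ketone, C6 dimethyl ketal and C3 silyl enol ether | O=C1[C@@]2(C)CC=C(O[Si](C)(C)C(C)(C)C)[C@@H](C(=O)OC)[C@H]2C(OC)(OC)C=C1C
A6 | alternative 3 | 4,4-dimethoxy-2,6-dimethylcyclohexa-2,5-dien-1-one | COC1(OC)C=C(C)C(=O)C(C)=C1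
A7 | alternative 3 | methyl (2Z)-3-{[tert-butyl(dimethyl)silyl]oxy}penta-2,4-dienoate | C=C/C(O[Si](C)(C)C(C)(C)C)=C/C(=O)OC
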